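**Retrosynthetic overview**
- Feature: the chain runs from the exocyclic =CH on C5 of the butenolide ring, through CH(CH3) (S), three CH2 and CH(CH3) (S), to the first CH of the E,E-diene. This stretch is the core of a C2-symmetric (3S,7S)-3,7-dimethylnona-1,8-diene. Both stereocentres are allylic and related by the axis.
- Late disconnections: the C4-OH comes from its methyl ether, the central sp2–sp2 bond of the diene from a Suzuki coupling (alkenyl-Bpin plus furyl alkenyl iodide), and the ylidene C5=CH from aldol/E1cB (methyl 3-methyltetronate plus an α-methyl aldehyde).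
- Both handles grow from the two homotopic vinyl groups of the diene. One is cut to CHO by mono-dihydroxylation and periodate; the other is borylated by cross-metathesis.
- The diene comes in one operation from achiral (2E,7E)-1,9-dibromonona-2,7-diene by double copper-catalysed SN2′ methylation. The dibromide is three steps from glutaraldehyde.
- Rings: none is formed. The furan is bought as 3-bromofuran and the butenolide as 3-methyltetronic acid.

Key step: step 4

Assumption: the (S,Sp) antipode of Taniaphos is written in step 4. The sense of induction is to be fixed beforehand on a simple (E)-alk-2-enyl bromide, and the equally available (R,Rp) antipode is used instead if that one delivers the S centres.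

**Step 1**
Reactants: 1 glutaraldehyde (50% aqueous solution); 2 triethyl phosphonoacetate
Product: 3 diethyl (2E,7E)-nona-2,7-dienedioate
Conditions: 2 (2.2 equiv), K2CO3, H2O, 0 °C to rt
Reagents that add atoms: triethyl phosphonoacetate 2, CCOC(=O)CP(=O)(OCC)OCC
Why: Double Horner–Wadsworth–Emmons olefination, in which the stabilised phosphonate anion works in water, draws the free dialdehyde out of its hydrates and should give the E-enoate at both ends.

**Step 2**
Reactants: 3 diethyl (2E,7E)-nona-2,7-dienedioate
Product: 4 (2E,7E)-nona-2,7-diene-1,9-diol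
Conditions: DIBAL-H (4.6 equiv), CH2Cl2, −78 to 0 °C; aq. Rochelle salt
Reagents that add atoms: none
Why: DIBAL-H reduces enoates by 1,2-hydride delivery only, so both esters should go to the E-allylic alcohols with the alkenes untouched.

**Step 3**
Reactants: 4 (2E,7E)-nona-2,7-diene-1,9-diol
Product: 5 (2E,7E)-1,9-dibromonona-2,7-diene
Conditions: PBr3 (0.8 equiv), Et2O, −10 to 0 °C; used promptly after a short silica plug
Reagents that add atoms: phosphorus tribromide, BrP(Br)Br
Why: Bromination of primary allylic alcohols with PBr3 runs through the phosphite ester and SN2 displacement at low temperature, which should keep the E geometry and avoid allylic transposition.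

**Step 4**
Reactants: 5 (2E,7E)-1,9-dibromonona-2,7-diene; 6 methylmagnesium bromide
Product: 7 (3S,7S)-3,7-dimethylnona-1,8-diene
Conditions: CuBr·SMe2 (5 mol%), (S,Sp)-Taniaphos (6 mol%), MeMgBr (3 M in Et2O, 2.6 equiv), CH2Cl2, −75 °C, slow addition of 5; MeOH quench; careful concentration (volatile)
Reagents that add atoms: methylmagnesium bromide 6, C[Mg]Br
Why: This is a copper-catalysed enantioselective allylic alkylation (SN2′) with a Grignard reagent, a reaction type established for unbranched aliphatic E-allyl bromides and here run at the two remote, independent ends of one substrate. The Taniaphos-bound methylcuprate adds oxidatively to the γ-carbon of each alkene anti to the departing bromide, and the σ-allylcopper(III) species undergoes reductive elimination before it can slip to the α-terminus, so each new C–CH3 bond forms at the internal carbon and leaves a vinyl group. No ring is closed. C3 and C7 are each set by the alkene face that the chiral diphosphine on copper exposes; the substrate is achiral and the ends lie three methylenes apart, so there is neither substrate bias nor cross-talk. The step needs branched-over-linear regioselectivity and the same facial sense twice, and these should be secured by the slim CH2 substituent on the γ-carbon, the E geometry from step 1, the bromide leaving group, CH2Cl2 at −75 °C and slow addition of 5, which starves the uncatalysed SN2 path. A wrong-face event at one end gives the meso (3R,7S) isomer rather than the enantiomer, so the C2 product should be enriched in enantiomeric purity beyond the single-event selectivity; because the meso and branched/linear isomers are hydrocarbons that plain silica will hardly resolve, their removal is planned on AgNO3-impregnated silica here and by HPLC at the stage of 15.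

**Step 5**
Reactants: 7 (3S,7S)-3,7-dimethylnona-1,8-diene
Product: 8 (3S,7S)-3,7-dimethylnon-8-ene-1,2-diol (both C2 epimers)
Conditions: OsO4 (1 mol%), NMO (0.5 equiv), acetone/H2O, 0 °C to rt; unreacted 7 recovered with pentane and recycled
Reagents that add atoms: N-methylmorpholine N-oxide, C[N+]1([O-])CCOCC1; water, O; osmium tetroxide (catalytic oxygen carrier), O=[Os](=O)(=O)=O
Why: In this Upjohn dihydroxylation with a deficit of oxidant the two vinyl groups are homotopic, so the first osmylation gives the same diol at either end, the polar diol is easily parted from 7 and from tetraol, and the uncontrolled carbinol centre is lost in step 6.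

**Step 6**
Reactants: 8 (3S,7S)-3,7-dimethylnon-8-ene-1,2-diol
Product: 9 (2S,6S)-2,6-dimethyloct-7-enal
Conditions: NaIO4 (1.2 equiv), THF/pH 7 buffer, 0 °C; used crude at once
Reagents that add atoms: none
Why: Malaprade glycol cleavage under buffered neutral conditions should release the α-methyl aldehyde without enolisation, so C2 keeps its S configuration.

**Step 7**
Reactants: 10 3-methyltetronic acid
Product: 11 4-methoxy-3-methylfuran-2(5H)-one
Conditions: Me2SO4 (1.1 equiv), K2CO3, acetone, reflux
Reagents that add atoms: dimethyl sulfate, COS(=O)(=O)OC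
Why: In this O-alkylation of a vinylogous acid the potassium tetronate should take the hard electrophile on the C4 oxygen rather than on the fully substituted C3.

**Step 8**
Reactants: 11 4-methoxy-3-methylfuran-2(5H)-one; 9 (2S,6S)-2,6-dimethyloct-7-enal
Product: 13 5-[(2S,6S)-1-hydroxy-2,6-dimethyloct-7-en-1-yl]-4-methoxy-3-methylfuran-2(5H)-one (epimers at C5 and C1′), via lithium dienolate 12 (not isolated)
Conditions: LDA (commercial solution, 1.05 equiv), THF, −78 °C; then 9, −78 °C; aq. NH4Cl
Reagents that add atoms: lithium diisopropylamide, [Li+].CC(C)[N-]C(C)C (lithium appears in 12 only)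
Why: In this vinylogous aldol addition LDA removes a C5 proton to give the 2-oxidofuran dienolate, which should add through C5 to the aldehyde at −78 °C faster than it enolises it, and the two uncontrolled new centres are both erased in step 9.

**Step 9**
Reactants: 13 aldol adduct
Product: 15 (5Z)-5-[(2S,6S)-2,6-dimethyloct-7-en-1-ylidene]-4-methoxy-3-methylfuran-2(5H)-one, via mesylate 14 (not isolated)
Conditions: MsCl, Et3N, CH2Cl2, 0 °C; then DBU, 0 °C to rt
Reagents that add atoms: methanesulfonyl chloride, CS(=O)(=O)Cl (atoms appear in 14 only)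
Why: Mesylation followed by E1cB elimination through the C5 anion is stereoconvergent and should favour the Z-ylidene, because in the E isomer the branched chain would clash with the C4 methoxy group, and DBU is too weak a base to touch the allylic methine.

**Step 10**
Reactants: 15 Z-ylidene tetronate; 16 vinylboronic acid pinacol ester
Product: 17 (5Z)-5-[(2S,6S,7E)-2,6-dimethyl-8-(4,4,5,5-tetramethyl-1,3,2-dioxaborolan-2-yl)oct-7-en-1-ylidene]-4-methoxy-3-methylfuran-2(5H)-one
Conditions: Hoveyda–Grubbs II (5 mol%), 16 (3 equiv), 1,4-benzoquinone (10 mol%), CH2Cl2, 40 °C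
Reagents that add atoms: vinylboronic acid pinacol ester 16, C=CB1OC(C)(C)C(C)(C)O1
Why: In this olefin cross-metathesis of a terminal alkene with vinyl-Bpin the bulky boronate and the allylic branch should favour the E-alkene, the trisubstituted electron-poor ylidene is inert, and benzoquinone suppresses Ru-hydride alkene migration past the stereocentre.

**Step 11**
Reactants: 18 (5-iodopent-1-yn-1-yl)trimethylsilane; 19 3-bromofuran
Product: 21 [5-(furan-3-yl)pent-1-yn-1-yl]trimethylsilane, via alkylzinc iodide 20 (not isolated)
Conditions: Zn dust (BrCH2CH2Br/TMSCl-activated), LiCl, THF, 40 °C; then 19, Pd(OAc)2 (2 mol%), SPhos (4 mol%), THF, rt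
Reagents that add atoms: zinc, [Zn] (appears in 20 only)
Why: In this Negishi coupling, LiCl-assisted zinc insertion into the primary iodide gives an alkylzinc that cannot cyclise onto the silyl alkyne (4-exo), and a bulky biarylphosphine on palladium should couple it with the heteroaryl bromide ahead of β-hydride elimination.

**Step 12**
Reactants: 21 [5-(furan-3-yl)pent-1-yn-1-yl]trimethylsilane
Product: 22 3-(pent-4-yn-1-yl)furan
Conditions: K2CO3 (cat.), MeOH, rt; careful concentration (volatile)
Reagents that add atoms: none
Why: Base-catalysed methanolysis (protiodesilylation) of an alkynylsilane is mild and leaves the furan untouched.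

**Step 13**
Reactants: 22 3-(pent-4-yn-1-yl)furan
Product: 24 3-[(4E)-5-iodo-4-methylpent-4-en-1-yl]furan, via alkenylalane 23 (not isolated)
Conditions: Me3Al (2.5 equiv), Cp2ZrCl2 (0.25 equiv), CH2Cl2, 0 °C to rt; then I2, THF, −30 °C
Reagents that add atoms: trimethylaluminium, C[Al](C)C; iodine, II
Why: Negishi zirconium-catalysed carboalumination adds Me and Al syn with aluminium at the terminal carbon, and iodinolysis with retention should give the E-trisubstituted iodide.

**Step 14**
Reactants: 17 alkenyl pinacol boronate; 24 3-[(4E)-5-iodo-4-methylpent-4-en-1-yl]furan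
Product: 25 (5Z)-5-[(2S,6S,7E,9E)-13-(furan-3-yl)-2,6,10-trimethyltrideca-7,9-dien-1-ylidene]-4-methoxy-3-methylfuran-2(5H)-one
Conditions: PdCl2(dppf)·CH2Cl2 (5 mol%), K3PO4 (3 equiv), THF/H2O (degassed), rt to 40 °C
Reagents that add atoms: none
Why: Suzuki–Miyaura coupling proceeds with retention at both sp2 partners, so the E,E-diene should result directly, and the mild phosphate base spares the lactone.

**Step 15**
Reactants: 25 O-methyl ether of the target
Product: 26 (5Z)-5-[(2S,6S,7E,9E)-13-(furan-3-yl)-2,6,10-trimethyltrideca-7,9-dien-1-ylidene]-4-hydroxy-3-methylfuran-2(5H)-one (target)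
Conditions: n-PrSLi (from n-PrSH and n-BuLi, 3 equiv), HMPA, rt, argon, dark; cold 0.5 M HCl, rapid extraction
Reagents that add atoms: none
Why: The soft thiolate demethylates the vinylogous methyl ester by SN2 attack and releases the stabilised tetronate anion, and since no acid or Lewis acid is present during the reaction, the furan, the diene, the Z-ylidene and both stereocentres should stay intact.

**Compound list**
1 | glutaraldehyde | O=CCCCC=O | starting material
2 | triethyl phosphonoacetate | CCOC(=O)CP(=O)(OCC)OCC | starting material
3 | diethyl (2E,7E)-nona-2,7-dienedioate | CCOC(=O)/C=C/CCC/C=C/C(=O)OCC | intermediate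
4 | (2E,7E)-nona-2,7-diene-1,9-diol | OC/C=C/CCC/C=C/CO | intermediate
5 | (2E,7E)-1,9-dibromonona-2,7-diene | BrC/C=C/CCC/C=C/CBr | intermediate
6 | methylmagnesium bromide | C[Mg]Br | starting material
7 | (3S,7S)-3,7-dimethylnona-1,8-diene | C=C[C@@H](C)CCC[C@H](C)C=C | intermediate
8 | (3S,7S)-3,7-dimethylnon-8-ene-1,2-diol (C2 epimers) | OCC(O)[C@@H](C)CCC[C@H](C)C=C | intermediate
9 | (2S,6S)-2,6-dimethyloct-7-enal | O=C[C@@H](C)CCC[C@H](C)C=C | intermediate
10 | 3-methyltetronic acid | CC1=C(O)COC1=O | starting material
11 | 4-methoxy-3-methylfuran-2(5H)-one | COC1=C(C)C(=O)OC1 | intermediate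
12 | lithium 4-methoxy-3-methylfuran-2-olate (not isolated) | [Li+].[O-]c1occ(OC)c1C | intermediate
13 | 5-[(2S,6S)-1-hydroxy-2,6-dimethyloct-7-en-1-yl]-4-methoxy-3-methylfuran-2(5H)-one (C5/C1′ epimers) | COC1=C(C)C(=O)OC1C(O)[C@@H](C)CCC[C@H](C)C=C | intermediate
14 | methanesulfonate of 13 (not isolated) | COC1=C(C)C(=O)OC1C(OS(C)(=O)=O)[C@@H](C)CCC[C@H](C)C=C | intermediate
15 | (5Z)-5-[(2S,6S)-2,6-dimethyloct-7-en-1-ylidene]-4-methoxy-3-methylfuran-2(5H)-one | COC1=C(C)C(=O)O/C1=C\[C@@H](C)CCC[C@H](C)C=C | intermediate
16 | vinylboronic acid pinacol ester | C=CB1OC(C)(C)C(C)(C)O1 | starting material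
17 | (5Z)-5-[(2S,6S,7E)-2,6-dimethyl-8-(pinacolatoboryl)oct-7-en-1-ylidene]-4-methoxy-3-methylfuran-2(5H)-one | COC1=C(C)C(=O)O/C1=C\[C@@H](C)CCC[C@H](C)/C=C/B2OC(C)(C)C(C)(C)O2 | intermediate
18 | (5-iodopent-1-yn-1-yl)trimethylsilane | C[Si](C)(C)C#CCCCI | starting material
19 | 3-bromofuran | Brc1ccoc1 | starting material
20 | [5-(trimethylsilyl)pent-4-yn-1-yl]zinc iodide (not isolated) | C[Si](C)(C)C#CCCC[Zn]I | intermediate
21 | [5-(furan-3-yl)pent-1-yn-1-yl]trimethylsilane | C[Si](C)(C)C#CCCCc1ccoc1 | intermediate
22 | 3-(pent-4-yn-1-yl)furan | C#CCCCc1ccoc1 | intermediate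
23 | [(1E)-5-(furan-3-yl)-2-methylpent-1-en-1-yl]dimethylalane (not isolated) | C[Al](C)/C=C(\C)CCCc1ccoc1 | intermediate
24 | 3-[(4E)-5-iodo-4-methylpent-4-en-1-yl]furan | I/C=C(\C)CCCc1ccoc1 | intermediate
25 | (5Z)-5-[(2S,6S,7E,9E)-13-(furan-3-yl)-2,6,10-trimethyltrideca-7,9-dien-1-ylidene]-4-methoxy-3-methylfuran-2(5H)-one | COC1=C(C)C(=O)O/C1=C\[C@@H](C)CCC[C@H](C)/C=C/C=C(\C)CCCc2ccoc2 | intermediate
26 | (5Z)-5-[(2S,6S,7E,9E)-13-(furan-3-yl)-2,6,10-trimethyltrideca-7,9-dien-1-ylidene]-4-hydroxy-3-methylfuran-2(5H)-one | CC1=C(O)/C(=C/[C@@H](C)CCC[C@H](C)/C=C/C=C(\C)CCCc2ccoc2)OC1=O | target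

**Step count**
Total steps: 15.
Longest linear sequence: 11 (steps 1–6, 8–10, 14, 15).

**Steps most likely to fail**

*Step 4.* Branched selectivity or facial selectivity may erode at one of the two ends, through uncatalysed SN2 background or equilibration of the allylcopper species. This would give isomeric hydrocarbons that are hard to remove, and volatile product may be lost as well.

The fallback sets out from diol 4 and comes back at aldehyde 9.
- Two-directional Sharpless asymmetric epoxidation (Ti(OiPr)4, D-(−)-diethyl tartrate, t-BuOOH, 4 Å sieves, CH2Cl2, −20 °C) should give (2R,3R,7R,8R)-2,3:7,8-diepoxynonane-1,9-diol F1.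
- Trimethylaluminium (hexane/CH2Cl2, 0 °C) opens 2,3-epoxy alcohols at C3 with inversion and should give (2S,3S,7S,8S)-3,7-dimethylnonane-1,2,8,9-tetraol F2.
- NaIO4 cleaves both glycols to (2S,6S)-2,6-dimethylheptanedial F3.
- One equivalent of methylenetriphenylphosphorane (THF, −78 °C) turns one of the two homotopic formyl groups into a vinyl group. This gives 9, so steps 5 and 6 drop out.

*Step 10.* Metathesis may be sluggish at the α-branched alkene. Homodimerisation may compete, and ruthenium-hydride alkene migration would erode the neighbouring stereocentre.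

The fallback sets out from 15 and comes back at boronate 17.
- Lemieux–Johnson cleavage (OsO4 cat., NaIO4, 2,6-lutidine, dioxane/H2O) should attack the monosubstituted vinyl ahead of the trisubstituted, electron-poor ylidene. It gives (2S,6S,7Z)-7-(3-methoxy-4-methyl-5-oxofuran-2(5H)-ylidene)-2,6-dimethylheptanal F4.
- A Takai-type chromium(II) olefination with 2-(dichloromethyl)-4,4,5,5-tetramethyl-1,3,2-dioxaborolane (CrCl2, LiI, THF, rt) is non-basic and E-selective. It should convert F4 into 17.

*Step 15.* The thiolate may add in conjugate fashion to the ylidene dienoate. The Z-ylidene may isomerise by addition–elimination, and the air- and acid-sensitive polyene may decay during a slow deprotection.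

The fallback sets out from 15 and comes back at target 26.
- The methyl ether is removed early with BBr3 (CH2Cl2, −78 to 0 °C). The furan and diene of 25 would not tolerate this reagent, but the isolated vinyl group of 15 should. The product is (5Z)-5-[(2S,6S)-2,6-dimethyloct-7-en-1-ylidene]-4-hydroxy-3-methylfuran-2(5H)-one F5.
- Cross-metathesis of the free acid with 16 (Hoveyda–Grubbs II, CH2Cl2, 40 °C) should give (5Z)-5-[(2S,6S,7E)-2,6-dimethyl-8-(pinacolatoboryl)oct-7-en-1-ylidene]-4-hydroxy-3-methylfuran-2(5H)-one F6.
- Suzuki coupling of F6 as its potassium tetronate with 24 (PdCl2(dppf), K3PO4 with one extra equivalent, THF/H2O), followed by mild acidification, gives 26 directly. No deprotection is then needed on the finished polyene.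

**Further compounds**
F1 | step 4 | (2R,3R,7R,8R)-2,3:7,8-diepoxynonane-1,9-diol | OC[C@H]1O[C@@H]1CCC[C@H]1O[C@@H]1CO
F2 | step 4 | (2S,3S,7S,8S)-3,7-dimethylnonane-1,2,8,9-tetraol | OC[C@@H](O)[C@@H](C)CCC[C@H](C)[C@H](O)CO
F3 | step 4 | (2S,6S)-2,6-dimethylheptanedial | O=C[C@@H](C)CCC[C@H](C)C=O
F4 | step 10 | (2S,6S,7Z)-7-(3-methoxy-4-methyl-5-oxofuran-2(5H)-ylidene)-2,6-dimethylheptanal | COC1=C(C)C(=O)O/C1=C\[C@@H](C)CCC[C@H](C)C=O
F5 | step 15 | (5Z)-5-[(2S,6S)-2,6-dimethyloct-7-en-1-ylidene]-4-hydroxy-3-methylfuran-2(5H)-one | CC1=C(O)/C(=C/[C@@H](C)CCC[C@H](C)C=C)OC1=O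
F6 | step 15 | (5Z)-5-[(2S,6S,7E)-2,6-dimethyl-8-(pinacolatoboryl)oct-7-en-1-ylidene]-4-hydroxy-3-methylfuran-2(5H)-one | CC1=C(O)/C(=C/[C@@H](C)CCC[C@H](C)/C=C/B2OC(C)(C)C(C)(C)O2)OC1=O
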